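**Assumption:** nymphaeol A is taken as the (2S)-flavanone with a (2E)-geranyl chain at C6, as drawn. Flavanone numbering (O1, C2, C3, C4, C4a, C5–C8, C8a; ring B primed) is used for all compounds, open-chain precursors included; geranyl = (2E)-3,7-dimethylocta-2,6-dien-1-yl, MOM = methoxymethyl.

## The problem

Nymphaeol A is a flavanone: ring A, a phloroglucinol-type benzene, is fused through C4a–C8a to the pyranone ring C, the catechol ring B sits on C2, and a geranyl chain sits on C6 between the C5 and C7 hydroxyls. The only stereocentre is C2 (S). It is benzylic, bonded to O1 and β to the C4 ketone, so nothing else in the molecule can control it, and base can erase it by opening ring C to the 2'-hydroxychalcone and reclosing. The classical chalcone cyclisation therefore fails twice: it gives the racemate, and with an unsymmetrical ring A it does not fix the chain at C6 rather than C8. The geranyl chain has two trisubstituted alkenes, which rule out hydrogenolysis, strong Lewis acids, BBr3-type ether cleavage and electrophilic oxidants, and under strong acid it cyclises onto the flanking phenols. The four phenols must carry groups that come off last under mild conditions, because the free catechol and ring A are easily oxidised. The enabling feature is that O1–C8a and C4–C4a are neighbouring bonds on ring A, so ring C can be laid across a C4a–C8a aryne in one annulation. The C5 oxygen next to C4a polarises that aryne so that an oxygen nucleophile enters at C8a and the carbanion appears at C4a, where the acyl carbon C4 must be attached. The O1–C2–C3–C4 unit is then a β-hydroxy ester whose carbinol centre is available by asymmetric ketone reduction.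

## Retrosynthesis

**21 to 20.** The four aryl O–CH2OMe bonds are cut last. MOM ethers are chosen over benzyl or methyl ethers because their removal needs neither hydrogen nor boron halides, which the geranyl chain forbids. They are chosen over silyl ethers because they survive fluoride in the key step. On ring A they also serve as directing groups for the metalation that places the chain. The forward step only has to be mild enough to leave the alkenes and C2 alone.

**20 to 11 and 16.** O1–C8a and C4–C4a are cut together, which opens ring C and divides the molecule into two halves of similar size. Cutting O1–C2 and C2–C3 (the chalcone route) would give up control of C2. Cutting O1–C2 alone would need an SN2 displacement at an electron-rich benzylic carbon. Cutting O1–C8a alone would need an aryl etherification on a very electron-rich, hindered ring. The chosen cut leaves the C2–O bond untouched, so a stereocentre made beforehand is only carried along. The forward reaction asks for three things: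
- aryne 17, released from silyl triflate 11, must accept the alkoxide at C8a and not at C4a;
- the aryl anion 19 must attack the ester faster than it is protonated;
- alkoxide 18 must not fragment by retro-aldol, and the product must not be opened by base.

The hydroxyl is therefore brought in as its trimethylsilyl ether 16. Fluoride then unmasks aryne and alkoxide together, in a flask that holds no O–H proton.

**16 to 15, 14, 13 and 12.** The O–Si bond is cut, then the carbinol C–H bond (ketone reduction), then the C3–C4 bond (carbomethoxylation of a methyl ketone), then the two MOM groups. This reaches commercial 3',4'-dihydroxyacetophenone 12 in four simple operations. Asymmetric transfer hydrogenation of β-keto ester 14 is preferred to an asymmetric acetate aldol because the catalyst class is dependable for aryl ketones. The buffered formic acid medium also spares the MOM ethers, which hot acidic methanol in a pressure hydrogenation might not.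

**11 to 8 and 7.** The C4a–Si and O–Tf bonds are traced to an ortho-bromophenol by the usual silyl-shift route to silylaryl triflates, and the C–Br bond to phenol 7. The two open positions of 7 are equivalent, so bromination has no regiochemical question. The forward steps ask only that the brominating agent prefers the phenol ring to the alkenes.

**7 to 6, 3, 4, 2 and 1.** The aryl–geranyl bond is cut between the two MOM ethers, where directed metalation of 3 is cooperative, and the chain comes from geranyl bromide 4. A TIPS ether holds the third oxygen during metalation and is then removed, so that this oxygen can become the triflate. The bis-MOM phenol 2 comes from phloroglucinol 1 by a statistical protection. This is the price of differentiating one oxygen of a threefold symmetric, very cheap starting material.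

## Roads not taken

**Alternative 1:** Ring A is built around the geranyl carbon by cutting C5–C6 and C7–C8. Heating the chiral 3-alkoxycyclobutenone A2 with the geranyl siloxyalkyne A3 would pass through a vinylketene, a [2+2] adduct and a 6π closure to give phenol A1. Its merits are real: the reaction type is established, the chain position follows from the mechanism, and no phloroglucinol has to be desymmetrised or brominated next to the chain. Its weak points lie in the substrate. In A2 the vinylogous-ester oxygen is a good leaving group β to an ester, so prolonged heating invites elimination to a cinnamate. A3 is a skipped enyne that needs a multi-step homologation. A1 still lacks the C4–C4a bond, and that closure is an acid-mediated acylation which the chain and the acetal groups tolerate poorly. This road is safer in precedent. Against that, the chosen plan closes both ring C bonds in one operation under fluoride at room temperature and is several steps shorter after the fragments are in hand.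

**Alternative 2:** C2–C3 is cut. A rhodium carbene generated from diazoketone A5 would insert into one enantiotopic C–H bond of the O1 benzyl ether and give A4, setting C2 by catalyst control. This is the more elegant answer to the stereochemical problem: no chiral fragment is carried, and the stereocentre is created under neutral conditions at the last C–C bond. For this target it has several weak points. An acceptor-only carbene next to an ether oxygen usually attacks the oxygen first, and the oxonium ylide then rearranges to a benzofuranone. The six-membered insertion is the less favoured ring size. Enantiocontrol with such carbenes is modest. The two nucleophilic alkenes of the chain and the electron-rich arenes offer cyclopropanation and ring-expansion pathways. A5 is also a diazoketone on a fully substituted ring bearing four phenolic silyl ethers. The chosen plan offers against this a stereocentre from a reliable reduction and a key step whose only selectivity issue, the regiochemistry of aryne addition, is decided by the substrate.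

**Alternative 3:** C3–C4 is cut as an alkene. A ruthenium alkylidene (second-generation Grubbs catalyst) formed at the vinyl group of diene A7 would close onto the silyl enol ether and give A6, whose hydrolysis leads to the same intermediate 20. Every step is of a known type, the conditions are neutral so C2 is never exposed to base, and the allylic ether stereocentre could come from asymmetric allylic etherification. In these respects it is better than the chosen plan. The weak points are structural. The enol ether is 1,1-disubstituted, electron-rich and flanked by two ortho substituents, so closure would be slow. The two trisubstituted alkenes of the chain can then compete for the catalyst, and the aryl allyl ether can isomerise or undergo Claisen rearrangement on heating. A7 also needs a C-acetyl group on the crowded ring A and an enol silylation, which adds steps. The chosen plan accepts one unprecedented step in exchange for a shorter route whose conditions do not touch the chain.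

Key step: step 11

## Route

**Step 1**
Reactants: 1 phloroglucinol
Product: 2 3,5-bis(methoxymethoxy)phenol
Conditions: MOMCl (2.0 equiv), i-Pr2NEt (2.2 equiv), DMF, 0 °C to rt; chromatography, mono- and tris-ethers recycled
Reagents that add atoms: chloromethyl methyl ether, COCCl
Why: O-alkylation of a threefold symmetric triol stopped at the statistical maximum of the bis-ether; the three ethers differ clearly in polarity, so separation and recycling are simple, and the loss falls on the cheapest compound of the route.

**Step 2**
Reactants: 2 3,5-bis(methoxymethoxy)phenol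
Product: 3 [3,5-bis(methoxymethoxy)phenoxy]triisopropylsilane
Conditions: TIPSCl, imidazole, DMF, rt
Reagents that add atoms: chlorotriisopropylsilane, CC(C)[Si](Cl)(C(C)C)C(C)C
Why: Routine silylation of a phenol; the bulky, non-coordinating TIPS ether withstands n-BuLi and screens its own ortho positions in the next step.

**Step 3**
Reactants: 3 [3,5-bis(methoxymethoxy)phenoxy]triisopropylsilane; 4 geranyl bromide
Product: 6 [4-geranyl-3,5-bis(methoxymethoxy)phenoxy]triisopropylsilane, via aryllithium 5 (not isolated)
Conditions: n-BuLi (1.1 equiv), THF, 0 °C, 1 h; CuBr·SMe2 (10 mol %), then 4, −78 °C to 0 °C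
Reagents that add atoms: none
Why: Directed ortho-metalation at the carbon flanked by two MOM ethers (cooperative coordination and inductive acidification), then copper-catalysed SN2 allylation at the primary carbon of 4, which leaves the 2E double bond in place.

**Step 4**
Reactants: 6 [4-geranyl-3,5-bis(methoxymethoxy)phenoxy]triisopropylsilane
Product: 7 4-geranyl-3,5-bis(methoxymethoxy)phenol
Conditions: TBAF (1.1 equiv), THF, 0 °C; aq. NH4Cl
Reagents that add atoms: none
Why: Fluoride cleavage of an aryl silyl ether; the MOM ethers and the diene are inert to fluoride.

**Step 5**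
Reactants: 7 4-geranyl-3,5-bis(methoxymethoxy)phenol
Product: 8 2-bromo-4-geranyl-3,5-bis(methoxymethoxy)phenol
Conditions: NBS (1.0 equiv), CH2Cl2, −78 °C
Reagents that add atoms: N-bromosuccinimide, O=C1CCC(=O)N1Br
Why: Electrophilic aromatic bromination ortho to the free hydroxyl of a phloroglucinol-type ring, which at low temperature should be far more nucleophilic than the trisubstituted alkenes; the two open positions are equivalent and one equivalent of reagent should stop at the monobromide.

**Step 6**
Reactants: 8 2-bromo-4-geranyl-3,5-bis(methoxymethoxy)phenol
Product: 11 4-geranyl-3,5-bis(methoxymethoxy)-2-(trimethylsilyl)phenyl trifluoromethanesulfonate, via silyl ether 9 (not isolated), via lithium phenoxide 10 (not isolated)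
Conditions: (Me3Si)2NH, THF, 65 °C, then evaporation; n-BuLi (1.1 equiv), THF, −100 °C to −78 °C; Tf2O (1.2 equiv), −100 °C to rt
Reagents that add atoms: hexamethyldisilazane, C[Si](C)(C)N[Si](C)(C)C; trifluoromethanesulfonic anhydride, O=S(=O)(OS(=O)(=O)C(F)(F)F)C(F)(F)F
Why: O-silylation, bromine–lithium exchange, anionic 1,3 O-to-C silyl shift (retro-Brook rearrangement) driven by phenoxide formation, and O-triflation; this is the standard one-flask route to ortho-silylaryl triflates and uses nothing that affects MOM ethers or alkenes.

**Step 7**
Reactants: 12 3',4'-dihydroxyacetophenone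
Product: 13 3',4'-bis(methoxymethoxy)acetophenone
Conditions: MOMCl (2.5 equiv), i-Pr2NEt, CH2Cl2, 0 °C to rt
Reagents that add atoms: chloromethyl methyl ether, COCCl
Why: Exhaustive O-alkylation of a catechol under mild base; the ketone is untouched.

**Step 8**
Reactants: 13 3',4'-bis(methoxymethoxy)acetophenone
Product: 14 methyl 3-[3,4-bis(methoxymethoxy)phenyl]-3-oxopropanoate
Conditions: NaH (2.5 equiv), (MeO)2CO, THF, reflux; AcOH, 0 °C
Reagents that add atoms: dimethyl carbonate, COC(=O)OC
Why: Claisen-type carbomethoxylation of the methyl ketone enolate, driven to completion by deprotonation of the β-keto ester formed; it creates the C3–C4 bond.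

**Step 9**
Reactants: 14 methyl 3-[3,4-bis(methoxymethoxy)phenyl]-3-oxopropanoate
Product: 15 methyl (S)-3-[3,4-bis(methoxymethoxy)phenyl]-3-hydroxypropanoate
Conditions: RuCl[(S,S)-TsDPEN](p-cymene) (1 mol %), HCO2H/Et3N (5:2), CH2Cl2, 30 °C
Reagents that add atoms: none
Why: Noyori–Ikariya asymmetric transfer hydrogenation; the aryl group lies next to the η6-arene of the catalyst as in acetophenone, so the (S,S) catalyst should deliver hydride to the face that gives the (S) carbinol (aryl outranks CH2CO2Me as it outranks CH3), and the buffered medium spares the MOM ethers.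

**Step 10**
Reactants: 15 methyl (S)-3-[3,4-bis(methoxymethoxy)phenyl]-3-hydroxypropanoate
Product: 16 methyl (S)-3-[3,4-bis(methoxymethoxy)phenyl]-3-(trimethylsilyloxy)propanoate
Conditions: TMSCl (1.2 equiv), Et3N, CH2Cl2, 0 °C; pentane, filtration, no aqueous acid
Reagents that add atoms: chlorotrimethylsilane, C[Si](C)(C)Cl
Why: Routine O-silylation that does not touch C2; it turns the hydroxyl into a latent alkoxide so that the key step runs without any O–H proton.

**Step 11**
Reactants: 11 4-geranyl-3,5-bis(methoxymethoxy)-2-(trimethylsilyl)phenyl trifluoromethanesulfonate (1.3 equiv); 16 methyl (S)-3-[3,4-bis(methoxymethoxy)phenyl]-3-(trimethylsilyloxy)propanoate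
Product: 20 (S)-5,7,3',4'-tetra-O-methoxymethyl nymphaeol A, via aryne 17 (not isolated), via caesium alkoxide 18 (not isolated), via aryl caesium 19 (not isolated)
Conditions: CsF (3 equiv), 18-crown-6 (0.3 equiv), THF, 0 °C to rt; pH 7 phosphate buffer
Reagents that add atoms: none
Why: Proposed new method: fluoride attacks the aryl silicon of 11 and the ortho triflate departs to give aryne 17, while fluoride at first and then the methoxide released later removes the trimethylsilyl group of 16, so alkoxide 18 appears only in low concentration and with no proton source present. The C5 alkoxy group distorts and polarises the aryne, so 18 should add at the distal carbon C8a and the charge should develop at C4a, where the adjacent C–O bond stabilises it inductively; this substrate control fixes the chain at C6 and not C8. Aryl caesium 19 then adds to the ester carbonyl in a 6-exo-trig closure of ring C and the tetrahedral intermediate expels methoxide, so O1–C8a and C4–C4a form in one operation. The closest known reaction type is the fluoride-triggered annulation of arynes with salicylate esters to xanthones, which follows the same sequence of O-arylation and intramolecular acyl substitution; new here are an aliphatic alkoxide as the nucleophile and a chroman-4-one as the ring formed. No stereocentre is created: the C2–O bond is never broken, so the (S) configuration of 15 should pass unchanged into 20. The step needs acyl capture to outrun protonation of 19, retro-aldol cleavage of 18 and base-induced opening of ring C in 20. The silyl ether protocol, THF in place of the more acidic acetonitrile, the six-membered transition state and the uptake of methoxide by silicon as MeOSiMe3 are meant to secure this, together with a neutral quench as soon as 16 is consumed.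

**Step 12**
Reactants: 20 (S)-5,7,3',4'-tetra-O-methoxymethyl nymphaeol A
Product: 21 nymphaeol A
Conditions: 3 M aq. HCl, MeOH, 40 °C, argon
Reagents that add atoms: none
Why: Acid-catalysed acetal exchange converts the four MOM ethers to dimethoxymethane; dilute acid does not epimerise a flavanone at C2, and conditions of this kind are the usual last step for prenylated and geranylated flavanones.

## Compound list

1 | phloroglucinol (benzene-1,3,5-triol) | Oc1cc(O)cc(O)c1 | starting material
2 | 3,5-bis(methoxymethoxy)phenol | COCOc1cc(O)cc(OCOC)c1 | intermediate
3 | [3,5-bis(methoxymethoxy)phenoxy]triisopropylsilane | COCOc1cc(OCOC)cc(O[Si](C(C)C)(C(C)C)C(C)C)c1 | intermediate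
4 | geranyl bromide, (2E)-1-bromo-3,7-dimethylocta-2,6-diene | CC(C)=CCC/C(C)=C/CBr | starting material
5 | 2,6-bis(methoxymethoxy)-4-(triisopropylsilyloxy)phenyllithium (formed in the flask) | [Li]c1c(OCOC)cc(O[Si](C(C)C)(C(C)C)C(C)C)cc1OCOC | intermediate
6 | [4-geranyl-3,5-bis(methoxymethoxy)phenoxy]triisopropylsilane | CC(C)=CCC/C(C)=C/Cc1c(OCOC)cc(O[Si](C(C)C)(C(C)C)C(C)C)cc1OCOC | intermediate
7 | 4-geranyl-3,5-bis(methoxymethoxy)phenol | CC(C)=CCC/C(C)=C/Cc1c(OCOC)cc(O)cc1OCOC | intermediate
8 | 2-bromo-4-geranyl-3,5-bis(methoxymethoxy)phenol | CC(C)=CCC/C(C)=C/Cc1c(OCOC)cc(O)c(Br)c1OCOC | intermediate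
9 | [2-bromo-4-geranyl-3,5-bis(methoxymethoxy)phenoxy]trimethylsilane (formed in the flask) | CC(C)=CCC/C(C)=C/Cc1c(OCOC)cc(O[Si](C)(C)C)c(Br)c1OCOC | intermediate
10 | lithium 4-geranyl-3,5-bis(methoxymethoxy)-2-(trimethylsilyl)phenoxide (formed in the flask) | CC(C)=CCC/C(C)=C/Cc1c(OCOC)cc([O-])c([Si](C)(C)C)c1OCOC.[Li+] | intermediate
11 | 4-geranyl-3,5-bis(methoxymethoxy)-2-(trimethylsilyl)phenyl trifluoromethanesulfonate | CC(C)=CCC/C(C)=C/Cc1c(OCOC)cc(OS(=O)(=O)C(F)(F)F)c([Si](C)(C)C)c1OCOC | intermediate
12 | 3',4'-dihydroxyacetophenone | CC(=O)c1ccc(O)c(O)c1 | starting material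
13 | 3',4'-bis(methoxymethoxy)acetophenone | CC(=O)c1ccc(OCOC)c(OCOC)c1 | intermediate
14 | methyl 3-[3,4-bis(methoxymethoxy)phenyl]-3-oxopropanoate | COC(=O)CC(=O)c1ccc(OCOC)c(OCOC)c1 | intermediate
15 | methyl (S)-3-[3,4-bis(methoxymethoxy)phenyl]-3-hydroxypropanoate | COC(=O)C[C@@H](c1ccc(OCOC)c(OCOC)c1)O | intermediate
16 | methyl (S)-3-[3,4-bis(methoxymethoxy)phenyl]-3-(trimethylsilyloxy)propanoate | COC(=O)C[C@@H](c1ccc(OCOC)c(OCOC)c1)O[Si](C)(C)C | intermediate
17 | 4-geranyl-3,5-bis(methoxymethoxy)benzyne, triple bond between the former C–OTf and C–Si carbons (formed in the flask) | CC(C)=CCC/C(C)=C/CC1=C(OCOC)C#CC=C1OCOC | intermediate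
18 | caesium (S)-1-[3,4-bis(methoxymethoxy)phenyl]-3-methoxy-3-oxopropan-1-olate (formed in the flask) | COC(=O)C[C@@H](c1ccc(OCOC)c(OCOC)c1)[O-].[Cs+] | intermediate
19 | methyl (S)-3-[3,4-bis(methoxymethoxy)phenyl]-3-[2-caesio-4-geranyl-3,5-bis(methoxymethoxy)phenoxy]propanoate (formed in the flask) | CC(C)=CCC/C(C)=C/Cc1c(OCOC)cc(O[C@@H](CC(=O)OC)c2ccc(OCOC)c(OCOC)c2)c([Cs])c1OCOC | intermediate
20 | (S)-5,7,3',4'-tetra-O-methoxymethyl nymphaeol A, (2S)-2-[3,4-bis(methoxymethoxy)phenyl]-6-geranyl-5,7-bis(methoxymethoxy)chroman-4-one | CC(C)=CCC/C(C)=C/Cc1c(OCOC)cc2c(c1OCOC)C(=O)C[C@@H](c1ccc(OCOC)c(OCOC)c1)O2 | intermediate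
21 | nymphaeol A, (2S)-2-(3,4-dihydroxyphenyl)-6-geranyl-5,7-dihydroxychroman-4-one | CC(C)=CCC/C(C)=C/Cc1c(O)cc2c(c1O)C(=O)C[C@@H](c1ccc(O)c(O)c1)O2 | target

## Step count and risks

Total: 12 steps. Longest linear sequence: 8 steps (steps 1 to 6, 11 and 12); the ring B branch (steps 7 to 10) joins at step 11.

**Step 11 (key step, proposed new method).**
- *What may go wrong:* protonation of the aryl anion before it reaches the ester, leaving an open aryl ether; retro-aldol fragmentation of the alkoxide before it meets the aryne; enolisation followed by β-elimination of the aryloxide; base-induced opening and reclosure of ring C in the product, with loss of configuration at C2.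
- *Fallback (known chemistry):* it sets out from bromophenol 8 and keto ester 14 and returns at 20. Transfer hydrogenation of 14 with the (R,R) catalyst would give methyl (R)-3-[3,4-bis(methoxymethoxy)phenyl]-3-hydroxypropanoate F1. Mitsunobu etherification of 8 with F1 (PPh3, DIAD, toluene, 0 °C) should give, with inversion at the carbinol carbon, methyl (S)-3-[3,4-bis(methoxymethoxy)phenyl]-3-[2-bromo-4-geranyl-3,5-bis(methoxymethoxy)phenoxy]propanoate F2. Bromine–lithium exchange (t-BuLi, THF, −100 °C) and Parham-type cyclisation of the aryllithium onto the ester would then close ring C to 20. Here O1–C2 and C4–C4a are formed in two separate steps, and the aryl anion is generated where no proton donor is present.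

**Step 5.**
- *What may go wrong:* attack of the bromonium source on the chain alkenes (bromocyclisation) or a second ring bromination, because the ring and the alkenes are both electron-rich.
- *Fallback:* it sets out from 6 and returns at 8, replacing the electrophilic bromination by an anionic one. Directed ortho-lithiation of 6 between the MOM and TIPS ethers (n-BuLi, TMEDA, THF, −78 °C) and a quench with BrCF2CF2Br, a bromine donor that ignores alkenes, would give [2-bromo-4-geranyl-3,5-bis(methoxymethoxy)phenoxy]triisopropylsilane F3. TBAF would then release 8.

**Step 6.**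
- *What may go wrong:* incomplete silyl migration, or protonation of the aryllithium, on a ring in which the anionic carbon is flanked by two oxygen substituents; triflation of the hindered phenoxide may be slow.
- *Fallback:* it sets out from 7 and returns at 11, and so also bypasses step 5. It uses carbamate-directed ortho-silylation in place of the bromide route. Reaction of 7 with isopropyl isocyanate (Et3N) would give 4-geranyl-3,5-bis(methoxymethoxy)phenyl N-isopropylcarbamate F4. N-silylation in the flask (TBSOTf, TMEDA), ortho-lithiation (n-BuLi, TMEDA, −78 °C) and TMSCl would give 4-geranyl-3,5-bis(methoxymethoxy)-2-(trimethylsilyl)phenyl N-isopropylcarbamate F5. Cleavage with Et2NH and DBU in MeCN would give 4-geranyl-3,5-bis(methoxymethoxy)-2-(trimethylsilyl)phenol F6, and PhNTf2 would convert it to 11.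

**Step 12.**
- *What may go wrong:* acid-promoted cyclisation of the chain onto the freed C5 or C7 hydroxyl, or hydration of the alkenes, before the last MOM group (at the hindered C5 oxygen) has gone.
- *Fallback:* it sets out from 20 and returns at 21 without any protic acid. TESOTf with 2,2'-bipyridyl (CH2Cl2, 0 °C) converts aryl MOM ethers directly into aryl silyl ethers and should give (S)-5,7,3',4'-tetra-O-triethylsilyl nymphaeol A F7. Buffered fluoride (TBAF with AcOH, THF, 0 °C) would then release 21.

## Further compounds

F1 | step 11 | methyl (R)-3-[3,4-bis(methoxymethoxy)phenyl]-3-hydroxypropanoate | COC(=O)C[C@H](c1ccc(OCOC)c(OCOC)c1)O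
F2 | step 11 | methyl (S)-3-[3,4-bis(methoxymethoxy)phenyl]-3-[2-bromo-4-geranyl-3,5-bis(methoxymethoxy)phenoxy]propanoate | CC(C)=CCC/C(C)=C/Cc1c(OCOC)cc(O[C@@H](CC(=O)OC)c2ccc(OCOC)c(OCOC)c2)c(Br)c1OCOC
F3 | step 5 | [2-bromo-4-geranyl-3,5-bis(methoxymethoxy)phenoxy]triisopropylsilane | CC(C)=CCC/C(C)=C/Cc1c(OCOC)cc(O[Si](C(C)C)(C(C)C)C(C)C)c(Br)c1OCOC
F4 | step 6 | 4-geranyl-3,5-bis(methoxymethoxy)phenyl N-isopropylcarbamate | CC(C)=CCC/C(C)=C/Cc1c(OCOC)cc(OC(=O)NC(C)C)cc1OCOC
F5 | step 6 | 4-geranyl-3,5-bis(methoxymethoxy)-2-(trimethylsilyl)phenyl N-isopropylcarbamate | CC(C)=CCC/C(C)=C/Cc1c(OCOC)cc(OC(=O)NC(C)C)c([Si](C)(C)C)c1OCOC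
F6 | step 6 | 4-geranyl-3,5-bis(methoxymethoxy)-2-(trimethylsilyl)phenol | CC(C)=CCC/C(C)=C/Cc1c(OCOC)cc(O)c([Si](C)(C)C)c1OCOC
F7 | step 12 | (S)-5,7,3',4'-tetra-O-triethylsilyl nymphaeol A | CC(C)=CCC/C(C)=C/Cc1c(O[Si](CC)(CC)CC)cc2c(c1O[Si](CC)(CC)CC)C(=O)C[C@@H](c1ccc(O[Si](CC)(CC)CC)c(O[Si](CC)(CC)CC)c1)O2
A1 | alternative 1 | methyl (S)-3-[3,4-bis(methoxymethoxy)phenyl]-3-[4-geranyl-3-hydroxy-5-(triisopropylsilyloxy)phenoxy]propanoate | CC(C)=CCC/C(C)=C/Cc1c(O)cc(O[C@@H](CC(=O)OC)c2ccc(OCOC)c(OCOC)c2)cc1O[Si](C(C)C)(C(C)C)C(C)C
A2 | alternative 1 | methyl (S)-3-[3,4-bis(methoxymethoxy)phenyl]-3-[(3-oxocyclobut-1-en-1-yl)oxy]propanoate | COC(=O)C[C@@H](c1ccc(OCOC)c(OCOC)c1)OC1=CC(=O)C1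
A3 | alternative 1 | {[(4E)-5,9-dimethyldeca-4,8-dien-1-yn-1-yl]oxy}triisopropylsilane | CC(C)=CCC/C(C)=C/CC#CO[Si](C(C)C)(C(C)C)C(C)C
A4 | alternative 2 | (S)-5,7,3',4'-tetra-O-tert-butyldimethylsilyl nymphaeol A | CC(C)=CCC/C(C)=C/Cc1c(O[Si](C)(C)C(C)(C)C)cc2c(c1O[Si](C)(C)C(C)(C)C)C(=O)C[C@@H](c1ccc(O[Si](C)(C)C(C)(C)C)c(O[Si](C)(C)C(C)(C)C)c1)O2
A5 | alternative 2 | 1-{6-[3,4-bis(tert-butyldimethylsilyloxy)benzyloxy]-2,4-bis(tert-butyldimethylsilyloxy)-3-geranylphenyl}-2-diazoethan-1-one | CC(C)=CCC/C(C)=C/Cc1c(O[Si](C)(C)C(C)(C)C)cc(OCc2ccc(O[Si](C)(C)C(C)(C)C)c(O[Si](C)(C)C(C)(C)C)c2)c(C(=O)C=[N+]=[N-])c1O[Si](C)(C)C(C)(C)C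
A6 | alternative 3 | (S)-4-(tert-butyldimethylsilyloxy)-6-geranyl-5,7,3',4'-tetrakis(methoxymethoxy)-2H-flav-3-ene | CC(C)=CCC/C(C)=C/Cc1c(OCOC)cc2c(c1OCOC)C(O[Si](C)(C)C(C)(C)C)=C[C@@H](c1ccc(OCOC)c(OCOC)c1)O2
A7 | alternative 3 | tert-butyl{[1-(2-{[(1S)-1-[3,4-bis(methoxymethoxy)phenyl]prop-2-en-1-yl]oxy}-5-geranyl-4,6-bis(methoxymethoxy)phenyl)ethenyl]oxy}dimethylsilane | CC(C)=CCC/C(C)=C/Cc1c(OCOC)cc(O[C@@H](C=C)c2ccc(OCOC)c(OCOC)c2)c(C(=C)O[Si](C)(C)C(C)(C)C)c1OCOC
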